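Numbering: ring carbons C1–C10, lactone oxygen on C6, C7 carries C11(=C13)–C12, acetoxy on C8, oxirane on C1–C10 with C14 on C10, enal olefin C4=C5 with C15 on C4.
Enabling feature: with the oxirane read as a C1=C10 olefin, C2 and C3 are neighbouring CH2 groups of the ten-membered ring and each is allylic (C2 to C1=C10, C3 to C4=C5). The C2–C3 bond is therefore the seam of two allyl halves, and it can be made from a sulfone-stabilised allyl anion at C2 and an allylic bromide at C3.
Retrosynthesis: remove the two acetates, the C15 aldehyde level, the oxirane oxygen and C13; cut C2–C3 (opens the carbocycle); then cut C4–C5, C1=C10, C8–C9 and C7–C8 to reach (S)-5-(hydroxymethyl)butenolide, which holds C5, C6, C7, C11 and C12.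
Forward: the five-membered oxygen ring is present from the start. The right arm grows first (C8 by cuprate addition, C9/C10/C14 by allylboration, C1/C2 by acrylate metathesis, then the C2 sulfone), the left arm second (C4/C3/C15 by a Morita–Baylis–Hillman reaction, then the C3 bromide). The ten-membered ring closes in step 20 and the oxirane ring comes last.
From step 4 to step 23 C12 is held as a methyl acetal instead of a lactone carbonyl, because three hydride steps and the palladium-catalysed desulfonylation would otherwise reduce the lactone or ionise its allylic C6–O bond. This also leaves the sulfone CH2 as the only acidic site in the ring closure.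
Stereochemistry: C6 comes from the chiral pool, C7 from anti conjugate addition, C8 from the pinene-derived allylborane, C1 and C10 from Sharpless epoxidation with D-(−)-tartrate. C2 cis to C9 on C1=C10 is fixed by a six-membered lactone template, and C3 cis to C6 on C4=C5 by ester-controlled SN2′ bromination.

Key step: step 20

Remark: C12 in all lactols and methyl acetals, C5 in 27, C2 in 31/32 and C11 in 37/38 arise as epimer mixtures. Each centre is erased later and carries no stereo label in the SMILES.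
Remark: by the CIP rules both ring olefins of 32–40 are E, although both are cis within the ring (C2 cis to C9, C3 cis to C6).

Step 1
Reactants: 1 (S)-5-(hydroxymethyl)furan-2(5H)-one
Product: 2 (S)-5-{[(tert-butyldimethylsilyl)oxy]methyl}furan-2(5H)-one
Conditions: TBSCl, imidazole, CH2Cl2, 0 → 25 °C
Reagents that add atoms: tert-butyldimethylsilyl chloride CC(C)(C)[Si](C)(C)Cl
Why: Imidazole-promoted silyl ether formation on a primary alcohol, which also provides the bulky C5 substituent that shields one butenolide face in step 2.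

Step 2
Reactants: 2 (S)-5-{[(tert-butyldimethylsilyl)oxy]methyl}furan-2(5H)-one; 3 vinylmagnesium bromide
Product: 5 (4R,5S)-5-{[(tert-butyldimethylsilyl)oxy]methyl}-4-vinyloxolan-2-one, via silyl ketene acetal 4 (not isolated)
Conditions: 3, CuBr·SMe2 (10 mol %), TMSCl, THF, −78 °C; aq NH4Cl
Reagents that add atoms: chlorotrimethylsilane C[Si](C)(C)Cl (retained only in 4)
Why: Copper-catalysed, TMSCl-accelerated 1,4-addition of a vinyl Grignard reagent to a butenolide, in which attack anti to the C6 CH2OTBS group sets C7 trans to C6 and work-up hydrolyses the silyl ketene acetal.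

Step 3
Reactants: 5 (4R,5S)-5-{[(tert-butyldimethylsilyl)oxy]methyl}-4-vinyloxolan-2-one
Product: 6 (4R,5S)-5-{[(tert-butyldimethylsilyl)oxy]methyl}-4-vinyloxolan-2-ol (lactol)
Conditions: iBu2AlH (1.1 equiv), CH2Cl2, −78 °C; Rochelle salt
Reagents that add atoms: none
Why: Partial reduction of a γ-lactone with one equivalent of DIBAL-H stops at the aluminium hemiacetal at low temperature and should give the lactol, whose new C12 centre is of no consequence.

Step 4
Reactants: 6 lactol
Product: 7 (2S,3R)-2-{[(tert-butyldimethylsilyl)oxy]methyl}-5-methoxy-3-vinyloxolane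
Conditions: MeOH, PPTS (cat.), 25 °C
Reagents that add atoms: methanol CO
Why: Acid-catalysed acetalisation through the cyclic oxocarbenium ion, which under the weak acid PPTS is much faster than methanolysis of the primary TBS ether.

Step 5
Reactants: 7 (2S,3R)-2-{[(tert-butyldimethylsilyl)oxy]methyl}-5-methoxy-3-vinyloxolane
Product: 9 (2S,3S)-2-{[(tert-butyldimethylsilyl)oxy]methyl}-5-methoxyoxolane-3-carbaldehyde, via secondary ozonide 8 (not isolated)
Conditions: O3, CH2Cl2, −78 °C (Sudan Red 7B end point); Me2S, −78 → 25 °C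
Reagents that add atoms: ozone [O-][O+]=O
Why: Ozonolysis with reductive work-up, in which the monosubstituted olefin reacts far faster than the acetal C–H bond when the gas stream is stopped at the indicator end point, and C7 stays in its more stable trans arrangement.

Step 6
Reactants: 10 3-chloro-2-(chloromethyl)prop-1-ene; 11 4-methoxybenzyl alcohol
Product: 12 1-({[2-(chloromethyl)prop-2-en-1-yl]oxy}methyl)-4-methoxybenzene
Conditions: NaH, 11, THF, 0 °C; 10 (3 equiv), Bu4NI (cat.), 50 °C
Reagents that add atoms: none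
Why: Williamson ether synthesis on a doubly allylic dichloride, run with excess 10 so that only one chloride is exchanged.

Step 7
Reactants: 9 (2S,3S)-2-{[(tert-butyldimethylsilyl)oxy]methyl}-5-methoxyoxolane-3-carbaldehyde; 12 1-({[2-(chloromethyl)prop-2-en-1-yl]oxy}methyl)-4-methoxybenzene
Product: 16 (1S)-1-[(2S,3R)-2-{[(tert-butyldimethylsilyl)oxy]methyl}-5-methoxyoxolan-3-yl]-3-{[(4-methoxybenzyl)oxy]methyl}but-3-en-1-ol, via allylmagnesium chloride 13 (not isolated), via allylborane 14 (not isolated), via borinate 15 (not isolated)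
Conditions: 12, Mg, THF, 0 °C; (−)-Ipc2BOMe, Et2O, −78 → 25 °C; 9, Et2O, −78 °C; 3 M NaOH, 30% H2O2, 25 °C
Reagents that add atoms: magnesium [Mg] (retained only in 13); (−)-B-methoxydiisopinocampheylborane COB([C@@H]1C[C@@H]2C[C@@H](C2(C)C)[C@H]1C)[C@@H]3C[C@@H]4C[C@@H](C4(C)C)[C@H]3C (retained only in 14 and 15)
Why: Brown asymmetric allylboration with a 2-substituted allyl group through a chair transition state, in which the borane derived from (+)-α-pinene attacks the Si face of the aldehyde and sets 8S, the sense also expected from Felkin–Anh attack anti to C6.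

Step 8
Reactants: 16 homoallylic alcohol (8S); 17 acryloyl chloride
Product: 18 acrylate ester of 16 (C8–O–CO–CH=CH2)
Conditions: 17, iPr2NEt, DMAP (cat.), CH2Cl2, 0 °C
Reagents that add atoms: none
Why: DMAP-catalysed O-acylation with an acid chloride attaches C1 and C2 to the C8 oxygen as the tethered metathesis partner.

Step 9
Reactants: 18 acrylate ester
Product: 19 (6S)-6-[(2S,3R)-2-{[(tert-butyldimethylsilyl)oxy]methyl}-5-methoxyoxolan-3-yl]-4-{[(4-methoxybenzyl)oxy]methyl}-5,6-dihydro-2H-pyran-2-one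
Conditions: second-generation Grubbs catalyst RuCl2(=CHPh)(PCy3)(H2IMes) (5 mol %), CH2Cl2, reflux
Reagents that add atoms: none
Why: Ring-closing metathesis of an acrylate with a 1,1-disubstituted olefin to a 4-substituted dihydropyranone, whose six-membered ring can only hold C9 and C2 cis on C10=C1 and so fixes the olefin geometry.

Step 10
Reactants: 19 dihydropyranone
Product: 20 (2E,5S)-5-[(2S,3R)-2-{[(tert-butyldimethylsilyl)oxy]methyl}-5-methoxyoxolan-3-yl]-3-{[(4-methoxybenzyl)oxy]methyl}pent-2-ene-1,5-diol (C2–OH and C8–OH; C2 cis to C9)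
Conditions: LiAlH4, Et2O, 0 °C
Reagents that add atoms: none
Why: Hydride reduction of an α,β-unsaturated δ-lactone to the ene-1,5-diol, 1,2-attack being normal for a β,β-disubstituted enoate, with acetal, PMB and silyl ethers inert and the olefin geometry retained.

Step 11
Reactants: 20 ene-diol
Product: 21 hydroxy sulfide (C2–SPh; C8–OH free)
Conditions: PhSSPh, Bu3P, THF, 0 → 25 °C
Reagents that add atoms: diphenyl disulfide c1ccccc1SSc1ccccc1
Why: Mukaiyama–Hata thioetherification (alkoxyphosphonium salt, SN2 by thiophenolate) is selective for the primary allylic alcohol over the hindered C8 carbinol, and the strongly nucleophilic thiolate should outrun cyclic ether formation.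

Step 12
Reactants: 21 hydroxy sulfide
Product: 22 bis-silyl sulfide (C8–OTBS; C5–OTBS; C2–SPh)
Conditions: TBSCl, imidazole, DMF, 40 °C
Reagents that add atoms: tert-butyldimethylsilyl chloride CC(C)(C)[Si](C)(C)Cl
Why: Imidazole-promoted silylation of the secondary alcohol is chosen over a silyl triflate because at the temperature this hindered carbinol needs, a triflate could activate the labile acetal.

Step 13
Reactants: 22 bis-silyl sulfide
Product: 23 allylic phenyl sulfone (C2–SO2Ph)
Conditions: Pr4N[RuO4] (10 mol %), NMO (4 equiv), 4 Å MS, MeCN, 40 °C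
Reagents that add atoms: N-methylmorpholine N-oxide C[N+]1([O-])CCOCC1
Why: Perruthenate-catalysed oxidation of a sulfide to the sulfone (Ley–Griffith reagent) runs under neutral anhydrous conditions that spare the trisubstituted olefin, the PMB ether and the acid-labile acetal.

Step 14
Reactants: 23 allylic phenyl sulfone
Product: 24 primary alcohol (C5–OH; C8–OTBS kept)
Conditions: CSA (cat.), MeOH/CH2Cl2, 0 °C
Reagents that add atoms: none
Why: Acid-catalysed methanolysis distinguishes silyl ethers by hindrance, removing the primary C5 group and leaving the secondary C8 group, while the methyl acetal only exchanges with the solvent methanol.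

Step 15
Reactants: 24 primary alcohol
Product: 25 C5 aldehyde
Conditions: Pr4N[RuO4] (5 mol %), NMO, 4 Å MS, CH2Cl2, 25 °C
Reagents that add atoms: none
Why: Ley–Griffith oxidation takes the primary alcohol to the aldehyde under neutral conditions that should not epimerise C6.

Step 16
Reactants: 25 C5 aldehyde; 26 methyl acrylate
Product: 27 Morita–Baylis–Hillman adduct (C5 carbinol; C4(=C3H2)–C15O2Me)
Conditions: 26 (excess), DABCO, MeOH, 25 °C
Reagents that add atoms: none
Why: Morita–Baylis–Hillman reaction, for which α-alkoxy aldehydes are among the faster electrophiles, forms C4–C5, and the uncontrolled C5 carbinol centre is erased in step 17.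

Step 17
Reactants: 27 Morita–Baylis–Hillman adduct
Product: 28 methyl (Z)-2-(bromomethyl)enoate (C5H=C4(C3H2Br)C15O2Me; C3 cis to C6)
Conditions: NBS, Me2S, CH2Cl2, 0 → 25 °C
Reagents that add atoms: N-bromosuccinimide O=C1CCC(=O)N1Br
Why: Bromination of a Morita–Baylis–Hillman alcohol with allylic transposition (SN2′ on the alkoxysulfonium salt), in which allylic strain against the ester places C6 trans to CO2Me and therefore cis to the new CH2Br group.

Step 18
Reactants: 28 bromo ester
Product: 29 bromo alcohol (C15–OH; C3–Br)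
Conditions: iBu2AlH (2.5 equiv), CH2Cl2, −78 °C
Reagents that add atoms: none
Why: 1,2-Reduction of a 2-(bromomethyl)enoate with DIBAL-H at −78 °C gives the allylic alcohol without touching the allylic bromide, the sulfone or the acetal.

Step 19
Reactants: 29 bromo alcohol
Product: 30 bromo sulfone, the ring-closure precursor: 2-methoxyoxolane bearing on C6 the (Z)-CH=C(CH2OTBS)CH2Br arm and on C7 the (8S)-CH(OTBS)CH2C(CH2OPMB)=CHCH2SO2Ph arm (E; C2 cis to C9)
Conditions: TBSOTf, 2,6-lutidine, CH2Cl2, −78 °C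
Reagents that add atoms: tert-butyldimethylsilyl triflate CC(C)(C)[Si](C)(C)OS(=O)(=O)C(F)(F)F
Why: Silyl triflate silylation with a hindered, non-nucleophilic pyridine base protects the primary C15 alcohol within minutes at −78 °C, before the base can be alkylated by the bromide or the acetal activated.

Step 20
Reactants: 30 bromo sulfone
Product: 32 ten-membered diene sulfone (C2–SO2Ph; C12 methyl acetal; 8-OTBS; 14-OPMB; 15-OTBS), via lithiated sulfone 31 (not isolated)
Conditions: LiN(SiMe3)2 (1.3 equiv), THF, 30 added by syringe pump to a final 2 mM, −78 → −20 °C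
Reagents that add atoms: lithium hexamethyldisilazide [Li]N([Si](C)(C)C)[Si](C)(C)C (lithium retained only in 31)
Why: The amide base removes a C2 proton, the only C–H acid within its reach now that C12 is an acetal, and the lithiated allyl sulfone 31 displaces bromide from C3 by SN2 attack through its α-carbon, which forms C2–C3. The closest known reaction type is the alkylation of allylic sulfone carbanions with allylic halides, used for head-to-head terpene couplings and for closing medium and large terpenoid carbocycles. The ten-membered ring closes in the 10-exo-tet mode, helped by the two cis-disposed olefins and the trans-substituted oxolane, which fold the chain so that C2 and C3 approach each other. The new centre C2 is not controlled and need not be, since it becomes CH2 in step 21, while C6, C7, C8 and both olefin geometries are untouched because neither π system is ionised. The step needs α- over γ-alkylation (γ-attack would build a quaternary C10 in an eight-membered ring), SN2 over SN2′ (C5 is shielded by the branched C6), closure over oligomerisation (slow addition, millimolar concentration) and no 1,4-loss of the C14 alkoxide (poor PMBO leaving group, lithium counter-ion, temperature at or below −20 °C).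

Step 21
Reactants: 32 ten-membered diene sulfone
Product: 33 ten-membered diene (C2 = CH2; C12 methyl acetal; 8-OTBS; 14-OPMB; 15-OTBS)
Conditions: PdCl2(dppp) (10 mol %), LiHBEt3 (3 equiv), THF, 0 °C
Reagents that add atoms: none
Why: Palladium-catalysed hydride desulfonylation of an allylic sulfone, in which zerovalent palladium ionises C2–S to a π-allyl complex whose C10 end is fully substituted, so hydride goes to C2 with the position and geometry of C1=C10 kept, and the allylic ethers at C6, C14 and C15 are not ionised.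

Step 22
Reactants: 33 ten-membered diene
Product: 34 lactol (C12–OH)
Conditions: AcOH/THF/H2O 3:1:1, 25 °C, stopped at full conversion
Reagents that add atoms: water O
Why: Hydrolysis of a 2-deoxyfuranoside-type acetal through its oxocarbenium ion, comparable in lability to a tetrahydrofuranyl ether, should be complete before the TBS ethers solvolyse.

Step 23
Reactants: 34 lactol
Product: 35 trans-fused γ-lactone (C11 = CH2)
Conditions: Pr4N[RuO4] (5 mol %), NMO, 4 Å MS, CH2Cl2, 25 °C
Reagents that add atoms: none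
Why: Ley–Griffith oxidation converts the lactol into the γ-lactone under neutral conditions that leave both olefins, the PMB ether and the silyl ethers alone.

Step 24
Reactants: 35 γ-lactone; 36 dimethyl(methylidene)ammonium iodide
Product: 39 α-methylene-γ-lactone (C11=C13; 8-OTBS; 14-OPMB; 15-OTBS), via Mannich base 37 (not isolated), via ammonium iodide 38 (not isolated)
Conditions: LiN(iPr)2, THF, −78 °C; 36, −78 → 25 °C; MeI, MeOH, 25 °C; aq NaHCO3, CH2Cl2
Reagents that add atoms: iodomethane CI (retained only in 38)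
Why: Eschenmoser methylenation (Mannich reaction of the lactone lithium enolate, N-methylation, Hofmann-type elimination) installs C13, and the transient C11 centre is lost in the elimination.

Step 25
Reactants: 39 α-methylene-γ-lactone
Product: 40 allylic alcohol (C14–OH)
Conditions: DDQ, CH2Cl2/pH 7 buffer, 0 °C
Reagents that add atoms: none
Why: Oxidative PMB cleavage with DDQ (benzylic hydride abstraction, then hydrolysis) leaves the silyl ethers, both ring olefins and the methylene lactone untouched.

Step 26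
Reactants: 40 allylic alcohol
Product: 41 (1R,10R)-epoxy alcohol
Conditions: Ti(OiPr)4 (20 mol %), D-(−)-diethyl tartrate (24 mol %), tBuOOH, 4 Å MS, CH2Cl2, −20 °C
Reagents that add atoms: tert-butyl hydroperoxide CC(C)(C)OO
Why: Sharpless asymmetric epoxidation of a 2,3-(E)-disubstituted allylic alcohol, in which D-(−)-tartrate directs oxygen to the face that gives 1R,10R, syn addition keeps C2 and C9 cis on the oxirane, and the hydroxyl-free C4=C5 and electron-poor C11=C13 olefins do not react.

Step 27
Reactants: 41 epoxy alcohol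
Product: 42 triol (C8–OH; C14–OH; C15–OH)
Conditions: HF·pyridine, pyridine, THF, 0 → 25 °C
Reagents that add atoms: none
Why: Fluoride-mediated desilylation with pyridine-buffered HF avoids the basic medium that could trigger Payne rearrangement or conjugate addition to the methylene lactone.

Step 28
Reactants: 42 triol
Product: 43 enal diol (C15 = CHO)
Conditions: MnO2 (activated, excess), CH2Cl2, 25 °C
Reagents that add atoms: none
Why: MnO2 oxidises only the allylic C15 alcohol, since C14–OH is now an epoxy carbinol and C8–OH an unactivated secondary alcohol, and gives the enal with the olefin geometry kept.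

Step 29
Reactants: 43 enal diol
Product: 44 target CNP0211286.1
Conditions: Ac2O, pyridine, DMAP (cat.), CH2Cl2, 0 → 25 °C
Reagents that add atoms: acetic anhydride CC(=O)OC(C)=O
Why: DMAP-catalysed acetylation of the two remaining hydroxyl groups at C8 and C14 completes the target without touching any stereocentre.

Compound list
1 | (S)-5-(hydroxymethyl)furan-2(5H)-one | O=C1C=C[C@@H](CO)O1 | starting material
2 | (S)-5-{[(tert-butyldimethylsilyl)oxy]methyl}furan-2(5H)-one | O=C1C=C[C@@H](CO[Si](C)(C)C(C)(C)C)O1 | intermediate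
3 | vinylmagnesium bromide | C=C[Mg]Br | starting material
4 | silyl ketene acetal: 5-(trimethylsilyloxy)-2,3-dihydrofuran with C6 CH2OTBS and C7 vinyl trans | C1=C(O[Si](C)(C)C)O[C@H](CO[Si](C)(C)C(C)(C)C)[C@H]1C=C | intermediate
5 | (4R,5S)-5-{[(tert-butyldimethylsilyl)oxy]methyl}-4-vinyloxolan-2-one | C1C(=O)O[C@H](CO[Si](C)(C)C(C)(C)C)[C@H]1C=C | intermediate
6 | (4R,5S)-5-{[(tert-butyldimethylsilyl)oxy]methyl}-4-vinyloxolan-2-ol | C1C(O)O[C@H](CO[Si](C)(C)C(C)(C)C)[C@H]1C=C | intermediate
7 | (2S,3R)-2-{[(tert-butyldimethylsilyl)oxy]methyl}-5-methoxy-3-vinyloxolane | C1C(OC)O[C@H](CO[Si](C)(C)C(C)(C)C)[C@H]1C=C | intermediate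
8 | secondary ozonide (1,2,4-trioxolane) of 7 | C1C(OC)O[C@H](CO[Si](C)(C)C(C)(C)C)[C@H]1C2OCOO2 | intermediate
9 | (2S,3S)-2-{[(tert-butyldimethylsilyl)oxy]methyl}-5-methoxyoxolane-3-carbaldehyde | C1C(OC)O[C@H](CO[Si](C)(C)C(C)(C)C)[C@H]1C=O | intermediate
10 | 3-chloro-2-(chloromethyl)prop-1-ene | C=C(CCl)CCl | starting material
11 | 4-methoxybenzyl alcohol | COc1ccc(CO)cc1 | starting material
12 | 1-({[2-(chloromethyl)prop-2-en-1-yl]oxy}methyl)-4-methoxybenzene | C=C(CCl)COCc1ccc(OC)cc1 | intermediate
13 | 2-{[(4-methoxybenzyl)oxy]methyl}allylmagnesium chloride | C=C(C[Mg]Cl)COCc1ccc(OC)cc1 | intermediate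
14 | B-(2-{[(4-methoxybenzyl)oxy]methyl}allyl)diisopinocampheylborane, Ipc groups from (+)-α-pinene | C=C(CB([C@@H]1C[C@@H]2C[C@@H](C2(C)C)[C@H]1C)[C@@H]3C[C@@H]4C[C@@H](C4(C)C)[C@H]3C)COCc5ccc(OC)cc5 | intermediate
15 | diisopinocampheylborinate of 16 (C8–O–BIpc2) | C1C(OC)O[C@H](CO[Si](C)(C)C(C)(C)C)[C@H]1[C@@H](OB([C@@H]2C[C@@H]3C[C@@H](C3(C)C)[C@H]2C)[C@@H]4C[C@@H]5C[C@@H](C5(C)C)[C@H]4C)CC(=C)COCc6ccc(OC)cc6 | intermediate
16 | (1S)-1-[(2S,3R)-2-{[(tert-butyldimethylsilyl)oxy]methyl}-5-methoxyoxolan-3-yl]-3-{[(4-methoxybenzyl)oxy]methyl}but-3-en-1-ol | C1C(OC)O[C@H](CO[Si](C)(C)C(C)(C)C)[C@H]1[C@@H](O)CC(=C)COCc2ccc(OC)cc2 | intermediate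
17 | acryloyl chloride | C=CC(=O)Cl | starting material
18 | acrylate ester of 16 | C1C(OC)O[C@H](CO[Si](C)(C)C(C)(C)C)[C@H]1[C@@H](OC(=O)C=C)CC(=C)COCc2ccc(OC)cc2 | intermediate
19 | (6S)-6-(oxolan-3-yl as in 16)-4-{[(4-methoxybenzyl)oxy]methyl}-5,6-dihydro-2H-pyran-2-one | C1C(OC)O[C@H](CO[Si](C)(C)C(C)(C)C)[C@H]1[C@@H]2CC(COCc3ccc(OC)cc3)=CC(=O)O2 | intermediate
20 | (2E,5S)-5-(oxolan-3-yl as in 16)-3-{[(4-methoxybenzyl)oxy]methyl}pent-2-ene-1,5-diol | C1C(OC)O[C@H](CO[Si](C)(C)C(C)(C)C)[C@H]1[C@@H](O)C/C(COCc2ccc(OC)cc2)=C\CO | intermediate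
21 | hydroxy sulfide: 20 with C2–SPh in place of C2–OH | C1C(OC)O[C@H](CO[Si](C)(C)C(C)(C)C)[C@H]1[C@@H](O)C/C(COCc2ccc(OC)cc2)=C\CSc3ccccc3 | intermediate
22 | bis-silyl sulfide: 21 with C8–OTBS | C1C(OC)O[C@H](CO[Si](C)(C)C(C)(C)C)[C@H]1[C@@H](O[Si](C)(C)C(C)(C)C)C/C(COCc2ccc(OC)cc2)=C\CSc3ccccc3 | intermediate
23 | allylic phenyl sulfone: 22 with C2–SO2Ph | C1C(OC)O[C@H](CO[Si](C)(C)C(C)(C)C)[C@H]1[C@@H](O[Si](C)(C)C(C)(C)C)C/C(COCc2ccc(OC)cc2)=C\CS(=O)(=O)c3ccccc3 | intermediate
24 | primary alcohol: 23 with C5–OH | C1C(OC)O[C@H](CO)[C@H]1[C@@H](O[Si](C)(C)C(C)(C)C)C/C(COCc2ccc(OC)cc2)=C\CS(=O)(=O)c3ccccc3 | intermediate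
25 | C5 aldehyde | C1C(OC)O[C@H](C=O)[C@H]1[C@@H](O[Si](C)(C)C(C)(C)C)C/C(COCc2ccc(OC)cc2)=C\CS(=O)(=O)c3ccccc3 | intermediate
26 | methyl acrylate | C=CC(=O)OC | starting material
27 | Morita–Baylis–Hillman adduct: C5H(OH)–C4(=CH2)–CO2Me on C6 | C1C(OC)O[C@H](C(O)C(=C)C(=O)OC)[C@H]1[C@@H](O[Si](C)(C)C(C)(C)C)C/C(COCc2ccc(OC)cc2)=C\CS(=O)(=O)c3ccccc3 | intermediate
28 | methyl (Z)-2-(bromomethyl)enoate, C3 cis to C6 | C1C(OC)O[C@H](/C=C(/C(=O)OC)CBr)[C@H]1[C@@H](O[Si](C)(C)C(C)(C)C)C/C(COCc2ccc(OC)cc2)=C\CS(=O)(=O)c3ccccc3 | intermediate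
29 | (Z)-bromo alcohol, C15–OH | C1C(OC)O[C@H](/C=C(/CO)CBr)[C@H]1[C@@H](O[Si](C)(C)C(C)(C)C)C/C(COCc2ccc(OC)cc2)=C\CS(=O)(=O)c3ccccc3 | intermediate
30 | bromo sulfone, ring-closure precursor (C3–Br, C2–SO2Ph, 8-OTBS, 14-OPMB, 15-OTBS, C12 methyl acetal) | C1C(OC)O[C@H](/C=C(/CO[Si](C)(C)C(C)(C)C)CBr)[C@H]1[C@@H](O[Si](C)(C)C(C)(C)C)C/C(COCc2ccc(OC)cc2)=C\CS(=O)(=O)c3ccccc3 | intermediate
31 | C2-lithiated sulfone of 30 | C1C(OC)O[C@H](/C=C(/CO[Si](C)(C)C(C)(C)C)CBr)[C@H]1[C@@H](O[Si](C)(C)C(C)(C)C)C/C(COCc2ccc(OC)cc2)=C\C([Li])S(=O)(=O)c3ccccc3 | intermediate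
32 | ten-membered diene sulfone: cyclodeca-1(10),4-diene, both olefins cis in the ring, fused to the 2-methoxyoxolane at C6/C7, SO2Ph on C2 | C1C(OC)O[C@@H]2/C=C(/CO[Si](C)(C)C(C)(C)C)CC(S(=O)(=O)c3ccccc3)/C=C(/COCc4ccc(OC)cc4)C[C@H](O[Si](C)(C)C(C)(C)C)[C@@H]12 | intermediate
33 | ten-membered diene, C2 = CH2, C12 methyl acetal | C1C(OC)O[C@@H]2/C=C(/CO[Si](C)(C)C(C)(C)C)CC/C=C(/COCc3ccc(OC)cc3)C[C@H](O[Si](C)(C)C(C)(C)C)[C@@H]12 | intermediate
34 | lactol of 33 | C1C(O)O[C@@H]2/C=C(/CO[Si](C)(C)C(C)(C)C)CC/C=C(/COCc3ccc(OC)cc3)C[C@H](O[Si](C)(C)C(C)(C)C)[C@@H]12 | intermediate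
35 | trans-fused γ-lactone | C1C(=O)O[C@@H]2/C=C(/CO[Si](C)(C)C(C)(C)C)CC/C=C(/COCc3ccc(OC)cc3)C[C@H](O[Si](C)(C)C(C)(C)C)[C@@H]12 | intermediate
36 | dimethyl(methylidene)ammonium iodide | C=[N+](C)C.[I-] | starting material
37 | Mannich base, C11–CH2NMe2 | CN(C)CC1C(=O)O[C@@H]2/C=C(/CO[Si](C)(C)C(C)(C)C)CC/C=C(/COCc3ccc(OC)cc3)C[C@H](O[Si](C)(C)C(C)(C)C)[C@@H]12 | intermediate
38 | trimethylammonium iodide of 37 | C[N+](C)(C)CC1C(=O)O[C@@H]2/C=C(/CO[Si](C)(C)C(C)(C)C)CC/C=C(/COCc3ccc(OC)cc3)C[C@H](O[Si](C)(C)C(C)(C)C)[C@@H]12.[I-] | intermediate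
39 | α-methylene-γ-lactone, 8-OTBS, 14-OPMB, 15-OTBS | C=C1C(=O)O[C@@H]2/C=C(/CO[Si](C)(C)C(C)(C)C)CC/C=C(/COCc3ccc(OC)cc3)C[C@H](O[Si](C)(C)C(C)(C)C)[C@@H]12 | intermediate
40 | allylic alcohol, C14–OH | C=C1C(=O)O[C@@H]2/C=C(/CO[Si](C)(C)C(C)(C)C)CC/C=C(/CO)C[C@H](O[Si](C)(C)C(C)(C)C)[C@@H]12 | intermediate
41 | (1R,10R)-epoxy alcohol | C=C1C(=O)O[C@@H]2/C=C(/CO[Si](C)(C)C(C)(C)C)CC[C@H]3O[C@@]3(CO)C[C@H](O[Si](C)(C)C(C)(C)C)[C@@H]12 | intermediate
42 | triol (8-OH, 14-OH, 15-OH) | C=C1C(=O)O[C@@H]2/C=C(/CO)CC[C@H]3O[C@@]3(CO)C[C@H](O)[C@@H]12 | intermediate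
43 | enal diol (15-al, 8-OH, 14-OH) | C=C1C(=O)O[C@@H]2/C=C(/C=O)CC[C@H]3O[C@@]3(CO)C[C@H](O)[C@@H]12 | intermediate
44 | CNP0211286.1, (1R,6R,7R,8S,10R) | C=C1C(=O)O[C@@H]2/C=C(/C=O)CC[C@H]3O[C@@]3(COC(C)=O)C[C@H](OC(C)=O)[C@@H]12 | target

Total step count: 29. Longest linear sequence: 28 steps (steps 1–5 and 7–29, from 1); step 6 is the only side branch.

Steps most likely to fail

Step 20 (ring closure). Intermolecular alkylation and 1,4-elimination of the C14 alkoxide may overtake the slow medium-ring SN2 closure. The fallback makes C2–C3 between two molecules and closes the carbocycle at C1=C10 instead. It sets out from 16 and returns at 33.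
- 16 is silylated (TBSCl, imidazole) to the bis-silyl ether F1.
- F1 is taken through the chemistry of steps 14–19 with the C10 methylidene group as a spectator. This gives in turn the primary alcohol F2, the aldehyde F3, the Morita–Baylis–Hillman adduct F4, the (Z)-bromo ester F5, the bromo alcohol F6 and the silyl ether bromide F7.
- Allylmagnesium bromide with catalytic Li2CuCl4 then displaces the C3 bromide and brings in C2 and C1, giving the triene F8.
- Ring-closing metathesis between the C1 vinyl and C10 methylidene groups (second-generation Hoveyda–Grubbs catalyst RuCl2(=CH-2-iPrOC6H4)(H2IMes), dilute toluene, 80 °C) should give 33. A ten-membered ring favours the cis olefin that is needed.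
- Steps 8–13, 20 and 21 then drop out.

Step 26 (epoxidation). Facial selectivity may be poor or turnover may stall if the ring conformation hides the olefin face that the tartrate complex must reach while C14–O is bound to titanium. The fallback uses an undirected, catalyst-controlled dioxirane before the PMB group is removed. It sets out from 39 and returns at 41.
- Shi epoxidation is run on 39 (D-fructose-derived ketone, Oxone 2KHSO5·KHSO4·K2SO4, K2CO3, MeCN/dimethoxymethane/H2O, 0 °C).
- The spiro transition-state model for trisubstituted olefins predicts the 1R,10R oxirane.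
- C4=C5 is deactivated by its two allylic C–O bonds.
- This should give the epoxy PMB ether F9, and DDQ then releases 41.

Step 16 (C4–C5 bond). Slow turnover of the amine catalysis on the branched aldehyde leaves time for epimerisation at C6 and for conjugate addition of the acidic C2 methylene group to the acrylate. The fallback replaces the catalytic cycle by a preformed vinylmetal nucleophile. It sets out from 25 and returns at 27.
- Hydroalumination of methyl propiolate with iBu2AlH/HMPA (THF, 0 °C) gives methyl 2-(diisobutylalumanyl)acrylate F10.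
- F10 should add to 25 within hours to give the same adduct 27.

Further compounds
F1 | step 20 | bis-silyl ether of 16 (C5–OTBS, C8–OTBS, C10=CH2) | C1C(OC)O[C@H](CO[Si](C)(C)C(C)(C)C)[C@H]1[C@@H](O[Si](C)(C)C(C)(C)C)CC(=C)COCc2ccc(OC)cc2
F2 | step 20 | primary alcohol (C5–OH) | C1C(OC)O[C@H](CO)[C@H]1[C@@H](O[Si](C)(C)C(C)(C)C)CC(=C)COCc2ccc(OC)cc2
F3 | step 20 | C5 aldehyde | C1C(OC)O[C@H](C=O)[C@H]1[C@@H](O[Si](C)(C)C(C)(C)C)CC(=C)COCc2ccc(OC)cc2
F4 | step 20 | Morita–Baylis–Hillman adduct | C1C(OC)O[C@H](C(O)C(=C)C(=O)OC)[C@H]1[C@@H](O[Si](C)(C)C(C)(C)C)CC(=C)COCc2ccc(OC)cc2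
F5 | step 20 | methyl (Z)-2-(bromomethyl)enoate | C1C(OC)O[C@H](/C=C(/C(=O)OC)CBr)[C@H]1[C@@H](O[Si](C)(C)C(C)(C)C)CC(=C)COCc2ccc(OC)cc2
F6 | step 20 | (Z)-bromo alcohol | C1C(OC)O[C@H](/C=C(/CO)CBr)[C@H]1[C@@H](O[Si](C)(C)C(C)(C)C)CC(=C)COCc2ccc(OC)cc2
F7 | step 20 | (Z)-silyl ether bromide | C1C(OC)O[C@H](/C=C(/CO[Si](C)(C)C(C)(C)C)CBr)[C@H]1[C@@H](O[Si](C)(C)C(C)(C)C)CC(=C)COCc2ccc(OC)cc2
F8 | step 20 | triene with C3–C2–C1H=CH2 chain | C1C(OC)O[C@H](/C=C(/CO[Si](C)(C)C(C)(C)C)CCC=C)[C@H]1[C@@H](O[Si](C)(C)C(C)(C)C)CC(=C)COCc2ccc(OC)cc2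
F9 | step 26 | (1R,10R)-epoxy PMB ether | C=C1C(=O)O[C@@H]2/C=C(/CO[Si](C)(C)C(C)(C)C)CC[C@H]3O[C@@]3(COCc4ccc(OC)cc4)C[C@H](O[Si](C)(C)C(C)(C)C)[C@@H]12
F10 | step 16 | methyl 2-(diisobutylalumanyl)acrylate | C=C([Al](CC(C)C)CC(C)C)C(=O)OC
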